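**Plan**

- Retrosynthesis: after removal of the protecting groups, the C3–OH bond and the O1–C2 bond of ring C are cut back to a 2'-hydroxychalcone. Its enone C=C (C2–C3 of the target) is cut by aldol logic into a ring A acetophenone and a ring B/D/E aldehyde.
- In that aldehyde, ring D is cut first at O(C3')–C-beta (Mitsunobu) and then at O(C4')–C-alpha (epoxide opening). This leads to 3,4-dihydroxybenzaldehyde and the trans epoxide of O-benzylconiferyl alcohol, which is cut at its alkene to O-benzylvanillin.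
- Enabling feature: ring D has two C(sp3)–O bonds, at C-alpha (bearing guaiacyl ring E) and at C-beta (bearing CH2OH), in a trans relation. That is the outcome of two successive SN2 inversions on a trans aryl epoxide by the two oxygens of the ring B catechol.
- Forward order: C3 chain on ring E, epoxide, ring B joined through O(C4')–C-alpha, ring D closed through O(C3')–C-beta, ring A joined by Claisen–Schmidt condensation, ring C closed oxidatively, C3 hydroxylated, deprotection.
- Stereochemistry: both centres come from the Sharpless epoxidation with L-(+)-diethyl tartrate, which gives the (2S,3S)-epoxide. C-alpha is inverted in the opening and C-beta in the Mitsunobu closure, giving the (2R,3R)-trans dioxane, which no later step touches.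

Key step: step 6

Remark: C-alpha is the ring D carbon bearing ring E and C-beta the one bearing CH2OH; ring B is the catechol ring with oxygens on C3' and C4'; 4-(benzyloxy)-3-methoxybenzaldehyde (O-benzylvanillin) is taken as a purchasable compound.

**Route**

Step 1
Reactants: 1 4-(benzyloxy)-3-methoxybenzaldehyde; 2 triethyl phosphonoacetate
Product: 3 ethyl (2E)-3-[4-(benzyloxy)-3-methoxyphenyl]prop-2-enoate
Conditions: NaH, THF, 0 °C to rt
Reagents that add atoms: none
Why: Horner–Wadsworth–Emmons olefination of an aromatic aldehyde with a stabilised phosphonate anion is reliably E-selective under thermodynamic control and tolerates the benzyl and methyl ethers.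

Step 2
Reactants: 3 ethyl (2E)-3-[4-(benzyloxy)-3-methoxyphenyl]prop-2-enoate
Product: 4 (2E)-3-[4-(benzyloxy)-3-methoxyphenyl]prop-2-en-1-ol
Conditions: i-Bu2AlH (2.5 equiv), CH2Cl2, −78 to 0 °C; aqueous potassium sodium tartrate work-up
Reagents that add atoms: none
Why: 1,2-reduction of the unsaturated ester by the aluminium hydride at low temperature should give the allylic alcohol without touching the alkene or the aryl ethers.

Step 3
Reactants: 4 (2E)-3-[4-(benzyloxy)-3-methoxyphenyl]prop-2-en-1-ol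
Product: 5 [(2S,3S)-3-[4-(benzyloxy)-3-methoxyphenyl]oxiran-2-yl]methanol
Conditions: Ti(OiPr)4 (10 mol %), L-(+)-diethyl tartrate (12 mol %), t-BuOOH (2 equiv, decane), 4 Å molecular sieves, CH2Cl2, −25 °C; cold aqueous NaOH/brine work-up, crude product used at once
Reagents that add atoms: tert-butyl hydroperoxide, CC(C)(C)OO
Why: Sharpless asymmetric epoxidation of an E-allylic alcohol, in which the Ti–tartrate–peroxide complex built from the L-(+)-tartrate delivers oxygen to the alkene face that gives the (2S,3S)-trans epoxy alcohol, so that both stereocentres are set by the catalyst while sieves, low temperature and a basic work-up protect the acid-labile p-alkoxyaryl epoxide.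

Step 4
Reactants: 5 [(2S,3S)-3-[4-(benzyloxy)-3-methoxyphenyl]oxiran-2-yl]methanol
Product: 6 {[(2S,3S)-3-[4-(benzyloxy)-3-methoxyphenyl]oxiran-2-yl]methoxy}tri(propan-2-yl)silane
Conditions: TIPSCl, imidazole, DMAP (cat.), CH2Cl2, 0 °C to rt; chromatography on Et3N-deactivated silica
Reagents that add atoms: chlorotriisopropylsilane, CC(C)[Si](Cl)(C(C)C)C(C)C
Why: Silylation of the only hydroxyl removes the Payne rearrangement pathway before any base is applied, and the triisopropylsilyl ether is chosen over smaller silyl groups because it should withstand the later KOH, I2/DMSO and dimethyldioxirane steps.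

Step 5
Reactants: 6 {[(2S,3S)-3-[4-(benzyloxy)-3-methoxyphenyl]oxiran-2-yl]methoxy}tri(propan-2-yl)silane; 7 3,4-dihydroxybenzaldehyde
Product: 8 4-{(1R,2S)-1-[4-(benzyloxy)-3-methoxyphenyl]-2-hydroxy-3-[(triisopropylsilyl)oxy]propoxy}-3-hydroxybenzaldehyde
Conditions: 7 (2.5 equiv), Cs2CO3 (0.5 equiv), DMF, 80 °C, argon
Reagents that add atoms: none
Why: Base-mediated SN2 opening of an aryl epoxide by a phenoxide, in which the more acidic 4-hydroxyl (para to the formyl group) carries the charge of the monophenoxide and attacks the benzylic C-alpha from the rear (aryl-activated, whereas C-beta is deactivated and shielded by the adjacent silyloxymethyl group), so that C-alpha is inverted to R and C-beta stays S, giving the erythro ether with the 3'-phenol and the C-beta hydroxyl free.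

Step 6
Reactants: 8 4-{(1R,2S)-1-[4-(benzyloxy)-3-methoxyphenyl]-2-hydroxy-3-[(triisopropylsilyl)oxy]propoxy}-3-hydroxybenzaldehyde
Product: 10 (2R,3R)-2-[4-(benzyloxy)-3-methoxyphenyl]-3-{[(triisopropylsilyl)oxy]methyl}-2,3-dihydro-1,4-benzodioxine-6-carbaldehyde, via alkoxyphosphonium phenoxide 9 (not isolated)
Conditions: PPh3 (1.5 equiv), DIAD (1.5 equiv), THF (0.02 M), 0 °C to rt
Reagents that add atoms: none
Why: PPh3 and DIAD form a betaine that deprotonates the 3'-phenol of ring B and turns the only free alcohol, the C-beta hydroxyl, into alkoxyphosphonium ion 9, from which the tethered 3'-phenoxide expels Ph3P=O by rear-side attack. The closest known reaction is the intramolecular Mitsunobu etherification that converts 2-(2-hydroxyalkoxy)phenols into 1,4-benzodioxanes. Ring D closes in a 6-exo-tet mode through the new O(C3')–C-beta bond. The ring stereocentre at C-beta is fixed by SN2 inversion of the Sharpless-derived (S)-carbinol to R, while C-alpha (R) is a spectator, so the erythro precursor maps onto the trans (2R,3R) dioxane. The step needs substitution with inversion rather than elimination toward C-alpha or the CH2O carbon, or ionisation with aryl participation; this is secured by the six-membered intramolecular trajectory, the acidity of the phenol, the absence of any other free hydroxyl (primary OH silylated, ring E phenol benzylated) and high dilution.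

Step 7
Reactants: 11 2,4,6-trihydroxyacetophenone
Product: 12 1-[2,4-bis(benzyloxy)-6-hydroxyphenyl]ethan-1-one
Conditions: BnBr (2.1 equiv), K2CO3 (2.2 equiv), DMF, rt
Reagents that add atoms: benzyl bromide, BrCc1ccccc1
Why: Williamson etherification stops at the dibenzyl ether because the remaining ortho hydroxyl is hydrogen-bonded to the ketone carbonyl and is the least nucleophilic of the three.

Step 8
Reactants: 10 (2R,3R)-2-[4-(benzyloxy)-3-methoxyphenyl]-3-{[(triisopropylsilyl)oxy]methyl}-2,3-dihydro-1,4-benzodioxine-6-carbaldehyde; 12 1-[2,4-bis(benzyloxy)-6-hydroxyphenyl]ethan-1-one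
Product: 13 (2E)-1-[2,4-bis(benzyloxy)-6-hydroxyphenyl]-3-[(2R,3R)-2-[4-(benzyloxy)-3-methoxyphenyl]-3-{[(triisopropylsilyl)oxy]methyl}-2,3-dihydro-1,4-benzodioxin-6-yl]prop-2-en-1-one
Conditions: KOH (50% aq), EtOH/THF, rt
Reagents that add atoms: none
Why: Claisen–Schmidt condensation of the methyl ketone enolate with the non-enolisable aldehyde gives the E-enone after E1cB dehydration, and neither dioxane stereocentre carries a hydrogen acidic enough to epimerise.

Step 9
Reactants: 13 (2E)-1-[2,4-bis(benzyloxy)-6-hydroxyphenyl]-3-[(2R,3R)-2-[4-(benzyloxy)-3-methoxyphenyl]-3-{[(triisopropylsilyl)oxy]methyl}-2,3-dihydro-1,4-benzodioxin-6-yl]prop-2-en-1-one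
Product: 14 5,7-bis(benzyloxy)-2-[(2R,3R)-2-[4-(benzyloxy)-3-methoxyphenyl]-3-{[(triisopropylsilyl)oxy]methyl}-2,3-dihydro-1,4-benzodioxin-6-yl]-4H-chromen-4-one
Conditions: I2 (10 mol %), DMSO, 120 °C
Reagents that add atoms: none
Why: Iodine-catalysed oxidative cyclisation of a 2'-hydroxychalcone with DMSO as terminal oxidant closes ring C by 6-endo-trig oxa-Michael addition of the phenol and dehydrogenation to the chromen-4-one, while benzyl ethers and the hindered silyl ether should survive and the trans dioxane is also the thermodynamically preferred isomer.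

Step 10
Reactants: 14 5,7-bis(benzyloxy)-2-[(2R,3R)-2-[4-(benzyloxy)-3-methoxyphenyl]-3-{[(triisopropylsilyl)oxy]methyl}-2,3-dihydro-1,4-benzodioxin-6-yl]-4H-chromen-4-one
Product: 16 5,7-bis(benzyloxy)-3-hydroxy-2-[(2R,3R)-2-[4-(benzyloxy)-3-methoxyphenyl]-3-{[(triisopropylsilyl)oxy]methyl}-2,3-dihydro-1,4-benzodioxin-6-yl]-4H-chromen-4-one, via flavone 2,3-epoxide 15 (not isolated)
Conditions: dimethyldioxirane (about 3 equiv, acetone), CH2Cl2, 0 °C to rt; then p-TsOH·H2O (cat.), CH2Cl2, rt
Reagents that add atoms: dimethyldioxirane, CC1(C)OO1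
Why: Electrophilic epoxidation of the enol-ether-like C2=C3 bond of a 5-O-protected flavone by the dioxirane, followed by acid-catalysed opening of epoxide 15 at C2 with loss of the C3 proton, should give the aromatic 3-hydroxychromenone, so the transient epoxide stereocentres disappear.

Step 11
Reactants: 16 5,7-bis(benzyloxy)-3-hydroxy-2-[(2R,3R)-2-[4-(benzyloxy)-3-methoxyphenyl]-3-{[(triisopropylsilyl)oxy]methyl}-2,3-dihydro-1,4-benzodioxin-6-yl]-4H-chromen-4-one
Product: 17 5,7-bis(benzyloxy)-2-[(2R,3R)-2-[4-(benzyloxy)-3-methoxyphenyl]-3-(hydroxymethyl)-2,3-dihydro-1,4-benzodioxin-6-yl]-3-hydroxy-4H-chromen-4-one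
Conditions: HF·pyridine, THF/pyridine, 0 °C to rt
Reagents that add atoms: none
Why: Fluoride-driven desilylation under mildly acidic, non-oxidising conditions frees the primary alcohol without exposing the flavonol to base or disturbing the benzyl ethers.

Step 12
Reactants: 17 5,7-bis(benzyloxy)-2-[(2R,3R)-2-[4-(benzyloxy)-3-methoxyphenyl]-3-(hydroxymethyl)-2,3-dihydro-1,4-benzodioxin-6-yl]-3-hydroxy-4H-chromen-4-one
Product: 18 3,5,7-trihydroxy-2-[(2R,3R)-2-(4-hydroxy-3-methoxyphenyl)-3-(hydroxymethyl)-2,3-dihydro-1,4-benzodioxin-6-yl]-4H-chromen-4-one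
Conditions: H2 (1 atm), Pd/C (10% palladium on carbon), EtOAc/MeOH, rt; stopped after uptake of three equivalents
Reagents that add atoms: none
Why: Catalytic hydrogenolysis cleaves the three primary aryl benzyl ethers faster than the secondary, cyclic and hindered benzylic C-alpha–O bond of ring D and leaves the flavonol C2=C3 bond and both stereocentres intact.

**Compound list**

1 | 4-(benzyloxy)-3-methoxybenzaldehyde | COc1cc(C=O)ccc1OCc1ccccc1 | starting material
2 | triethyl phosphonoacetate | CCOC(=O)CP(=O)(OCC)OCC | starting material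
3 | ethyl (2E)-3-[4-(benzyloxy)-3-methoxyphenyl]prop-2-enoate | CCOC(=O)/C=C/c1ccc(OCc2ccccc2)c(OC)c1 | intermediate
4 | (2E)-3-[4-(benzyloxy)-3-methoxyphenyl]prop-2-en-1-ol | OC/C=C/c1ccc(OCc2ccccc2)c(OC)c1 | intermediate
5 | [(2S,3S)-3-[4-(benzyloxy)-3-methoxyphenyl]oxiran-2-yl]methanol | COc1cc([C@@H]2O[C@H]2CO)ccc1OCc1ccccc1 | intermediate
6 | {[(2S,3S)-3-[4-(benzyloxy)-3-methoxyphenyl]oxiran-2-yl]methoxy}tri(propan-2-yl)silane | COc1cc([C@@H]2O[C@H]2CO[Si](C(C)C)(C(C)C)C(C)C)ccc1OCc1ccccc1 | intermediate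
7 | 3,4-dihydroxybenzaldehyde | O=Cc1ccc(O)c(O)c1 | starting material
8 | 4-{(1R,2S)-1-[4-(benzyloxy)-3-methoxyphenyl]-2-hydroxy-3-[(triisopropylsilyl)oxy]propoxy}-3-hydroxybenzaldehyde (erythro) | COc1cc([C@H]([C@H](CO[Si](C(C)C)(C(C)C)C(C)C)O)Oc2ccc(C=O)cc2O)ccc1OCc1ccccc1 | intermediate
9 | alkoxyphosphonium phenoxide zwitterion of 8 (Ph3P+ on the C-beta oxygen, 3'-phenoxide) | COc1cc([C@H]([C@H](CO[Si](C(C)C)(C(C)C)C(C)C)O[P+](c2ccccc2)(c2ccccc2)c2ccccc2)Oc2ccc(C=O)cc2[O-])ccc1OCc1ccccc1 | intermediate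
10 | (2R,3R)-2-[4-(benzyloxy)-3-methoxyphenyl]-3-{[(triisopropylsilyl)oxy]methyl}-2,3-dihydro-1,4-benzodioxine-6-carbaldehyde | COc1cc([C@H]2Oc3ccc(C=O)cc3O[C@@H]2CO[Si](C(C)C)(C(C)C)C(C)C)ccc1OCc1ccccc1 | intermediate
11 | 2,4,6-trihydroxyacetophenone | CC(=O)c1c(O)cc(O)cc1O | starting material
12 | 1-[2,4-bis(benzyloxy)-6-hydroxyphenyl]ethan-1-one | CC(=O)c1c(O)cc(OCc2ccccc2)cc1OCc1ccccc1 | intermediate
13 | (2E)-1-[2,4-bis(benzyloxy)-6-hydroxyphenyl]-3-[(2R,3R)-2-[4-(benzyloxy)-3-methoxyphenyl]-3-{[(triisopropylsilyl)oxy]methyl}-2,3-dihydro-1,4-benzodioxin-6-yl]prop-2-en-1-one | COc1cc([C@H]2Oc3ccc(/C=C/C(=O)c4c(O)cc(OCc5ccccc5)cc4OCc4ccccc4)cc3O[C@@H]2CO[Si](C(C)C)(C(C)C)C(C)C)ccc1OCc1ccccc1 | intermediate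
14 | 5,7-bis(benzyloxy)-2-[(2R,3R)-2-[4-(benzyloxy)-3-methoxyphenyl]-3-{[(triisopropylsilyl)oxy]methyl}-2,3-dihydro-1,4-benzodioxin-6-yl]-4H-chromen-4-one | COc1cc([C@H]2Oc3ccc(-c4cc(=O)c5c(OCc6ccccc6)cc(OCc6ccccc6)cc5o4)cc3O[C@@H]2CO[Si](C(C)C)(C(C)C)C(C)C)ccc1OCc1ccccc1 | intermediate
15 | 2,3-epoxide of flavone 14 (both epoxide faces, dioxane centres 2R,3R) | COc1cc([C@H]2Oc3ccc(C45OC4C(=O)c4c(OCc6ccccc6)cc(OCc6ccccc6)cc4O5)cc3O[C@@H]2CO[Si](C(C)C)(C(C)C)C(C)C)ccc1OCc1ccccc1 | intermediate
16 | 5,7-bis(benzyloxy)-3-hydroxy-2-[(2R,3R)-2-[4-(benzyloxy)-3-methoxyphenyl]-3-{[(triisopropylsilyl)oxy]methyl}-2,3-dihydro-1,4-benzodioxin-6-yl]-4H-chromen-4-one | COc1cc([C@H]2Oc3ccc(-c4oc5cc(OCc6ccccc6)cc(OCc6ccccc6)c5c(=O)c4O)cc3O[C@@H]2CO[Si](C(C)C)(C(C)C)C(C)C)ccc1OCc1ccccc1 | intermediate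
17 | 5,7-bis(benzyloxy)-2-[(2R,3R)-2-[4-(benzyloxy)-3-methoxyphenyl]-3-(hydroxymethyl)-2,3-dihydro-1,4-benzodioxin-6-yl]-3-hydroxy-4H-chromen-4-one | COc1cc([C@H]2Oc3ccc(-c4oc5cc(OCc6ccccc6)cc(OCc6ccccc6)c5c(=O)c4O)cc3O[C@@H]2CO)ccc1OCc1ccccc1 | intermediate
18 | 3,5,7-trihydroxy-2-[(2R,3R)-2-(4-hydroxy-3-methoxyphenyl)-3-(hydroxymethyl)-2,3-dihydro-1,4-benzodioxin-6-yl]-4H-chromen-4-one | COc1cc([C@H]2Oc3ccc(-c4oc5cc(O)cc(O)c5c(=O)c4O)cc3O[C@@H]2CO)ccc1O | target

**Step count and risks**

Total step count: 12. Longest linear sequence: 11 (steps 1 to 6 and 8 to 12; step 7 is a one-step side branch).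

Steps most likely to fail:

1. Step 5. The stabilised 4-phenoxide is a weak nucleophile, so the opening may be slow. Alkylation through the 3-oxygen or on both oxygens, or partial ionisation of the p-alkoxybenzylic C–O bond with loss of configuration at C-alpha, could then compete. The fallback sets out from 5 and 7 and comes back at 8; it fixes the ring B regiochemistry by protection and activates the epoxide by chelation. Compound 7 would be alkylated through its dianion (NaH, 2.2 equiv, DMSO; allyl bromide, 1 equiv), which reacts at the more nucleophilic 3-oxygen, to give 3-(allyloxy)-4-hydroxybenzaldehyde F1. Ti(OiPr)4-mediated, hydroxyl-directed opening of the free epoxy alcohol 5 at C3 by F1 (CH2Cl2, rt) should give 3-(allyloxy)-4-{(1R,2S)-1-[4-(benzyloxy)-3-methoxyphenyl]-2,3-dihydroxypropoxy}benzaldehyde F2. TIPSCl/imidazole would silylate its primary hydroxyl, with no phenol competing, to give 3-(allyloxy)-4-{(1R,2S)-1-[4-(benzyloxy)-3-methoxyphenyl]-2-hydroxy-3-[(triisopropylsilyl)oxy]propoxy}benzaldehyde F3. Deallylation catalysed by zerovalent palladium (Pd(PPh3)4, K2CO3, MeOH, rt) would then free the 3'-phenol, which is compound 8.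

2. Step 3. The p-alkoxyaryl epoxy alcohol may be opened by the alcohols present under Lewis-acid catalysis, or decompose during work-up and purification, which would cost yield and enantiomeric purity. The fallback sets out from 4 and comes back at 6. Compound 4 would first be silylated (TIPSCl, imidazole, CH2Cl2) to [(2E)-3-[4-(benzyloxy)-3-methoxyphenyl]prop-2-en-1-yl]oxy-tri(propan-2-yl)silane F4. F4 would be epoxidised under Shi conditions with the enantiomer of the D-fructose-derived ketone catalyst (the L-series ketone, obtainable from L-sorbose), KHSO5 (Oxone) and K2CO3 buffer in MeCN/dimethoxymethane/water at 0 °C. Since the D-ketone gives the (R,R) series with E-aryl alkenes, its enantiomer should give the (2S,3S)-epoxide 6 directly, in a basic medium without a Lewis acid or a free hydroxyl.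

3. Step 10. Epoxidation of the C2=C3 bond is slow, so the dioxirane may instead oxidise the benzylic C–H bonds of the benzyl ethers and of C-alpha or the electron-rich ring E, or conversion may stay incomplete. The fallback sets out from 14 and comes back at 16; it replaces electrophilic oxidation by deprotonation and borylation. Compound 14 would be deprotonated at C3 with LiN(i-Pr)2 (THF, −78 °C) to the 3-lithioflavone F5. This would be trapped with B(OMe)3 as the dimethyl flavone-3-boronate F6 and oxidised in the same flask with H2O2/AcOH to flavonol 16.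

**Further compounds**

F1 | step 5 | 3-(allyloxy)-4-hydroxybenzaldehyde | C=CCOc1cc(C=O)ccc1O
F2 | step 5 | 3-(allyloxy)-4-{(1R,2S)-1-[4-(benzyloxy)-3-methoxyphenyl]-2,3-dihydroxypropoxy}benzaldehyde | COc1cc([C@H]([C@H](CO)O)Oc2ccc(C=O)cc2OCC=C)ccc1OCc1ccccc1
F3 | step 5 | 3-(allyloxy)-4-{(1R,2S)-1-[4-(benzyloxy)-3-methoxyphenyl]-2-hydroxy-3-[(triisopropylsilyl)oxy]propoxy}benzaldehyde | COc1cc([C@H]([C@H](CO[Si](C(C)C)(C(C)C)C(C)C)O)Oc2ccc(C=O)cc2OCC=C)ccc1OCc1ccccc1
F4 | step 3 | [(2E)-3-[4-(benzyloxy)-3-methoxyphenyl]prop-2-en-1-yl]oxy-tri(propan-2-yl)silane | CC(C)[Si](OC/C=C/c1ccc(OCc2ccccc2)c(OC)c1)(C(C)C)C(C)C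
F5 | step 10 | 3-lithio derivative of flavone 14 | COc1cc([C@H]2Oc3ccc(-c4oc5cc(OCc6ccccc6)cc(OCc6ccccc6)c5c(=O)c4[Li])cc3O[C@@H]2CO[Si](C(C)C)(C(C)C)C(C)C)ccc1OCc1ccccc1
F6 | step 10 | dimethyl 3-boronate of flavone 14 | COc1cc([C@H]2Oc3ccc(-c4oc5cc(OCc6ccccc6)cc(OCc6ccccc6)c5c(=O)c4B(OC)OC)cc3O[C@@H]2CO[Si](C(C)C)(C(C)C)C(C)C)ccc1OCc1ccccc1
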